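## The problem

- The target is a B-type procyanidin tetramer of four (−)-epicatechin units (C2 R and C3 R in each): unit 1-(4β→6)-unit 2-(4β→8)-unit 3-(4β→6)-unit 4, with unit 4 the terminal unit (C4H2).
- A synthesis has to make three interflavan bonds, each from C4 of ring C of one unit to ring A of the next. Each upper C4 is a stereocentre that must be β, trans to O3 (eleven stereocentres in all).
- The eight C2/C3 centres can be bought with the monomer. Each C4 centre can be controlled by its own unit, since a nucleophile adds to the planar C4 cation anti to the pseudo-axial C3–OH and the C2 aryl group.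
- The hard part is regiochemical. Ring A is a phloroglucinol ether whose C8 is intrinsically more nucleophilic than C6, yet two of the three bonds (to unit 2 and to unit 4) must go to C6, and they flank the one bond that goes to C8 (unit 3).
- Every unit is both a nucleophile (ring A C–H) and a potential electrophile (C4), so unprogrammed coupling gives oligomer mixtures.
- The free polyphenol is sensitive to air and base (catechol rings B, epimerisable C2) and to acid (interflavan bonds cleave). The phenols must stay masked to the end and the last step must be mild and reductive.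
- The feature that makes the key step possible: the bond C4 (ring C, unit 2)–C8 (ring A, unit 3) divides the molecule into two halves of identical constitution and configuration, each an epicatechin-(4β→6)-epicatechin. C8 of ring A in units 1, 2 and 4 bears only hydrogen in the target, so a removable halogen can sit on each of these three carbons while C8 of unit 3 alone stays free.

## Retrosynthesis

**12 ⇒ 11.** Cut: the sixteen phenolic O–benzyl bonds and three ring A carbon–halogen bonds (Br at C8 of units 1 and 2, Cl at C8 of unit 4). Benzyl ethers and aryl halides fall together under hydrogenolysis, so no strong acid or base meets the free tetramer. 11 already has the whole skeleton and all eleven stereocentres; the forward step only has to reduce.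

**11 ⇒ 6 + 10 (key cut).** Cut: C4 (unit 2)–C8 (unit 3).
- Against its neighbours: either outer C4–C6 bond, if made last, would have to form at C6 of a brominated ring in the presence of the more electron-rich C6–H of unit 3, and would split the molecule 3 + 1.
- The central bond is the only one that goes to the intrinsically favoured C8. It splits 11 into two dimers of half its size with the same epicatechin-(4β→6)-epicatechin skeleton.
- 6 (units 1 and 2) carries bromine at both C8 carbons and an aryl sulfide at C4 of unit 2. 10 (units 3 and 4) has chlorine at C8 of unit 4, no leaving group, and a free C8–H only in unit 3.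
- The forward reaction must ionise 6 at C4 of unit 2 with a thiophile that leaves ethers, halides and interflavan bonds alone, and the arene must enter β. By design 6 cannot act as a nucleophile at any C8, 10 cannot act as an electrophile, and 11 can do neither.

**6 ⇒ 4 + 5 and 10 ⇒ 8 ⇒ 4 + 7.** Cut: the two C4–C6 bonds, both with the same electrophile 4.
- The nucleophiles 5 and 7 have a halogen at C8, so C6 is the only ring A carbon that can react. The contra-electronic regiochemistry becomes the only possible one.
- Bromine at C8 of 4 keeps electrophile and product from reacting at C8 during the coupling.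
- 5 already carries at C4 the aryl sulfide that becomes the leaving group of 6. The forward coupling must therefore ionise the C4 ether of 4 with an oxophilic acid that does not touch the C4–S bond.
- In 8 the bromine inherited by unit 3 must be replaced by hydrogen before the union while the halogen of unit 4 stays. This is why unit 4 carries chlorine, which bromine–lithium exchange leaves alone (8 ⇒ 10).

**5 ⇒ 4 ⇒ 3 ⇒ 2 ⇒ 1 and 7 ⇒ 2.** 5 is 4 after exchange of the C4 ether for a thiol; 4 is 3 after bromination at C8; 3 is 2 after oxidative etherification at C4; 7 is 2 after chlorination at C8; 2 is the tetrabenzyl ether of commercial 1. One chiral starting material supplies all eight C2/C3 centres, and 4 serves three times: as unit 1, as unit 3 and as the precursor of unit 2.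

## Roads not taken

Alternative 1: (the most obvious) grow the chain one unit at a time from the terminal unit, so that the last cut is C4 (unit 1)–C6 (unit 2).
- Sequence: 7 + 4 → 8 → 10, then 10 + 4 → trimer A1, then A1 + 4 → 11, each bond by the same acid-promoted Friedel–Crafts alkylation. The forward key step would be alkylation of A1 at C6 of its top unit.
- In A1 that C6–H sits on a brominated ring, while unit 3 still has a C6–H on an unhalogenated, more electron-rich ring that cannot be capped selectively. The cation of 4 should go to the wrong ring.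
- In the chosen plan the C4 (unit 1)–C6 (unit 2) bond is made in 6 before unit 3 is present. The linear order also puts three couplings in series instead of two in parallel and one union.

Alternative 2: keep the central cut but form the bond by oxidative dehydrogenative self-coupling of one dimer.
- DDQ would take hydride from C4H2 of the lower unit of 10, and a second molecule of 10 would capture the cation at C8 of its upper unit. This gives A2 with no leaving-group chemistry and no second dimer.
- A2 still holds a C4H2 group and a free C8–H, so it re-enters the coupling. Step-growth statistics for such a self-complementary monomer keep the single-coupling product below one third of the mass at any conversion.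
- DDQ can also take the doubly benzylic C4–H of the existing interflavan bond, and the electron-rich nucleophile is exposed to the oxidant.
- The chosen plan gives each partner one role only, so the union stops after one bond.

Alternative 3: cut each interflavan bond with reversed polarity, ring A as the organometallic nucleophile and C4 as a carbonyl carbon.
- A C6-lithiated unit such as A4 would add to the C4 ketone A3 (from 2 by silylation of O3 and oxidation of C4). Ionic deoxygenation of the resulting tertiary benzylic position would complete the bond.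
- Hydride would reach the diaryl-stabilised C4 cation from the β face, anti to O3. The new aryl group would end up α (3,4-cis), the wrong epimer at every linkage.
- A4 needs a halogen at C6, which ring A halogenation does not place (it goes to C8).
- Each bond would cost extra redox and protecting-group steps. In the chosen plan C4 is ionised directly from the ether or sulfide and the arene enters β.

Key step: step 9

## Route

Remark: the four secondary 3-OH groups are carried unprotected throughout; this is assumed to be tolerated in every step, as is usual for benzylated flavan-3-ol couplings. "Tetra-O-benzyl" always means the 5,7,3',4'-tetrabenzyl ether; C2 and C3 of every unit keep the configuration of 1.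

Step 1
Reactants: 1 (−)-epicatechin
Product: 2 5,7,3',4'-tetra-O-benzyl-(−)-epicatechin
Conditions: BnBr (4.4 equiv), K2CO3, DMF, 0 °C → rt
Reagents that add atoms: benzyl bromide, BrCc1ccccc1
Why: Williamson etherification; K2CO3 deprotonates only the four phenols, so the secondary 3-OH stays free and C2/C3 are not touched.

Step 2
Reactants: 2 5,7,3',4'-tetra-O-benzyl-(−)-epicatechin
Product: 3 4β-(2-ethoxyethoxy)-5,7,3',4'-tetra-O-benzylepicatechin
Conditions: DDQ (1.5 equiv), 2-ethoxyethanol (5 equiv), CH2Cl2, rt
Reagents that add atoms: 2-ethoxyethanol, CCOCCO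
Why: Benzylic oxidative etherification: DDQ abstracts hydride from C4–H (activated by O1, O5 and O7 of ring A) and the alcohol captures the cation anti to the pseudo-axial C3–OH and the C2 aryl group, giving the 4β ether (3,4-trans). The C4 configuration of 3 to 5 is of no consequence later, since C4 is ionised again.

Step 3
Reactants: 3 4β-(2-ethoxyethoxy)-5,7,3',4'-tetra-O-benzylepicatechin
Product: 4 8-bromo-4β-(2-ethoxyethoxy)-5,7,3',4'-tetra-O-benzylepicatechin
Conditions: NBS (1.0 equiv), CH2Cl2, −78 → −20 °C
Reagents that add atoms: N-bromosuccinimide, O=C1CCC(=O)N1Br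
Why: Electrophilic aromatic bromination of ring A; C8 is the more reactive position of benzylated flavan-3-ols and C6 is further shielded by the 5-benzyloxy group pressed against the C4 substituent. Neutral conditions leave the acid-labile C4 ether intact.

Step 4
Reactants: 4 8-bromo-4β-(2-ethoxyethoxy)-5,7,3',4'-tetra-O-benzylepicatechin
Product: 5 8-bromo-4β-(2,6-dimethylphenylthio)-5,7,3',4'-tetra-O-benzylepicatechin
Conditions: 2,6-Me2C6H3SH (3 equiv), BF3·OEt2 (0.3 equiv), CH2Cl2, −78 → −40 °C
Reagents that add atoms: 2,6-dimethylbenzenethiol, Cc1cccc(C)c1S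
Why: Acid-catalysed SN1 exchange at C4 through the ring-A-stabilised cation; the thiol adds to the β face (trans to O3) and its excess outruns alkylation of C6 of a second molecule. The weakly basic, ortho-shielded aryl sulfide is inert to oxophilic acids at low temperature and serves as a latent leaving group.

Step 5
Reactants: 4 8-bromo-4β-(2-ethoxyethoxy)-5,7,3',4'-tetra-O-benzylepicatechin and 5 8-bromo-4β-(2,6-dimethylphenylthio)-5,7,3',4'-tetra-O-benzylepicatechin
Product: 6 (8-bromo-5,7,3',4'-tetra-O-benzylepicatechin)-(4β→6)-[8-bromo-4β-(2,6-dimethylphenylthio)-5,7,3',4'-tetra-O-benzylepicatechin] (units 1 and 2)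
Conditions: TMSOTf (0.2 equiv), CH2Cl2, −78 °C, 4 added slowly to 5 (2.5 equiv, excess recovered); Et3N quench
Reagents that add atoms: none
Why: Friedel–Crafts alkylation of ring A by the C4 cation of 4: in 5 C8 is brominated, so C6 is the only ring A carbon left, and attack anti to O3 sets C4 of unit 1 as β. The silyl triflate ionises the ether leaving group of 4 but not the C4–S bond of 5 (hard versus soft activation). Excess 5 and slow addition of 4 hold back self-alkylation of 4 at its own C6.

Step 6
Reactants: 2 5,7,3',4'-tetra-O-benzyl-(−)-epicatechin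
Product: 7 8-chloro-5,7,3',4'-tetra-O-benzylepicatechin
Conditions: NCS (1.05 equiv), DMF, 0 °C → rt
Reagents that add atoms: N-chlorosuccinimide, O=C1CCC(=O)N1Cl
Why: Electrophilic aromatic chlorination with the same C8 preference as bromination. Chlorine is chosen for unit 4 because it survives the later bromine–lithium exchange and falls in the final hydrogenolysis.

Step 7
Reactants: 4 8-bromo-4β-(2-ethoxyethoxy)-5,7,3',4'-tetra-O-benzylepicatechin and 7 8-chloro-5,7,3',4'-tetra-O-benzylepicatechin
Product: 8 (8-bromo-5,7,3',4'-tetra-O-benzylepicatechin)-(4β→6)-(8-chloro-5,7,3',4'-tetra-O-benzylepicatechin)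
Conditions: TMSOTf (0.2 equiv), CH2Cl2, −78 °C, 4 added slowly to 7 (3 equiv, excess recovered); Et3N quench
Reagents that add atoms: none
Why: Same Friedel–Crafts alkylation as step 5: C6 of 7 is the only free ring A position and β attack sets C4 of unit 3. The bromine of 4 prevents electrophile and product from reacting at C8 of unit 3 during the coupling.

Step 8
Reactants: 8 (8-bromo-5,7,3',4'-tetra-O-benzylepicatechin)-(4β→6)-(8-chloro-5,7,3',4'-tetra-O-benzylepicatechin)
Product: 10 (5,7,3',4'-tetra-O-benzylepicatechin)-(4β→6)-(8-chloro-5,7,3',4'-tetra-O-benzylepicatechin) (units 3 and 4), via C8-lithiated dilithium dialkoxide 9 (not isolated)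
Conditions: n-BuLi (3.5 equiv), THF, −78 °C; then MeOH, −78 °C → rt
Reagents that add atoms: none
Why: Halogen–lithium exchange is fast for the aryl bromide and negligible for the aryl chloride at −78 °C; the two alkoxides form first and methanol then protonates C8 of unit 3. No stereocentre is involved.

Step 9
Reactants: 6 (units 1 and 2, C4 sulfide) and 10 (units 3 and 4, free C8–H in unit 3)
Product: 11 (8-bromo-5,7,3',4'-tetra-O-benzylepicatechin)-(4β→6)-(8-bromo-5,7,3',4'-tetra-O-benzylepicatechin)-(4β→8)-(5,7,3',4'-tetra-O-benzylepicatechin)-(4β→6)-(8-chloro-5,7,3',4'-tetra-O-benzylepicatechin)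
Conditions: AgOTf (AgOSO2CF3, 2 equiv), 2,6-di-tert-butyl-4-methylpyridine (2 equiv), 4 Å MS, CH2Cl2, −40 → 0 °C, dark; 10 (1.5 equiv)
Reagents that add atoms: none
Why: AgOTf binds the sulfur of 6 and the C4–S bond of unit 2 ionises to a C4 cation stabilised by O1 and the ring A oxygens; C8 of ring A of unit 3 in 10 adds to it and the hindered pyridine takes up the proton. The closest known reaction type is the thiophile-promoted Friedel–Crafts coupling of C4-thio flavan-3-ols with benzylated flavan-3-ol nucleophiles, used with monomeric and oligomeric partners. No ring is closed: one C–C bond joins two dimers into the full twelve-ring skeleton. The only new stereocentre, C4 of unit 2, is set by unit 2 itself: in the half-chair cation the C2 aryl group is pseudo-equatorial and the C3–OH pseudo-axial on the α face, so the arene enters from the β face (3,4-trans), whatever the configuration of the departed sulfide. Site selectivity in 10 rests on the intrinsic C8 over C6 preference of benzylated ring A, on the two benzyloxy groups flanking C6 of unit 3, and on chlorine at C8 of unit 4. Chemoselectivity rests on the caps: 6 has bromine on both C8 carbons and offers only the C6–H of a brominated ring, 10 has no leaving group, and 11 has neither a leaving group nor a free C8–H, so neither partner nor product can react a second time. The buffered, soft activation leaves benzyl ethers, aryl halides, free 3-OH groups and the existing interflavan bonds untouched.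

Step 10
Reactants: 11 protected, halogen-capped tetramer
Product: 12 epicatechin-(4β→6)-epicatechin-(4β→8)-epicatechin-(4β→6)-epicatechin (CNP0120618.1)
Conditions: H2 (1 atm), Pd(OH)2/C, Et3N (3.3 equiv), THF/MeOH/H2O, rt; filtration, lyophilisation
Reagents that add atoms: none
Why: Heterogeneous hydrogenolysis cleaves the sixteen benzyl ethers and hydrodehalogenates the two aryl bromides and the aryl chloride. The amine traps HBr and HCl, which would otherwise cleave the interflavan bonds, and assists aryl chloride reduction; ring C ether bonds, interflavan bonds and all eleven stereocentres are untouched.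

## Compound list

1 | (−)-epicatechin | Oc1cc(O)c2c(c1)O[C@H](c5ccc(O)c(O)c5)[C@H](O)C2 | starting material

2 | 5,7,3',4'-tetra-O-benzyl-(−)-epicatechin | O(Cc4ccccc4)c1cc(OCc4ccccc4)c2c(c1)O[C@H](c5ccc(OCc4ccccc4)c(OCc4ccccc4)c5)[C@H](O)C2 | intermediate

3 | 4β-(2-ethoxyethoxy)-5,7,3',4'-tetra-O-benzylepicatechin | O(Cc4ccccc4)c1cc(OCc4ccccc4)c2c(c1)O[C@H](c5ccc(OCc4ccccc4)c(OCc4ccccc4)c5)[C@H](O)[C@H]2OCCOCC | intermediate

4 | 8-bromo-4β-(2-ethoxyethoxy)-5,7,3',4'-tetra-O-benzylepicatechin | O(Cc4ccccc4)c1cc(OCc4ccccc4)c2c(c1Br)O[C@H](c5ccc(OCc4ccccc4)c(OCc4ccccc4)c5)[C@H](O)[C@H]2OCCOCC | intermediate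

5 | 8-bromo-4β-(2,6-dimethylphenylthio)-5,7,3',4'-tetra-O-benzylepicatechin | O(Cc4ccccc4)c1cc(OCc4ccccc4)c2c(c1Br)O[C@H](c5ccc(OCc4ccccc4)c(OCc4ccccc4)c5)[C@H](O)[C@H]2Sc1c(C)cccc1C | intermediate

6 | dimer of units 1 and 2: 8-bromo top unit, (4β→6), 8-bromo lower unit with 4β-(2,6-dimethylphenylthio) group, octa-O-benzyl | O(Cc4ccccc4)c1cc(OCc4ccccc4)c2c(c1Br)O[C@H](c5ccc(OCc4ccccc4)c(OCc4ccccc4)c5)[C@H](O)[C@H]2c1c(OCc4ccccc4)c(Br)c2c(c1OCc4ccccc4)[C@H](Sc1c(C)cccc1C)[C@@H](O)[C@@H](c5ccc(OCc4ccccc4)c(OCc4ccccc4)c5)O2 | intermediate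

7 | 8-chloro-5,7,3',4'-tetra-O-benzylepicatechin | O(Cc4ccccc4)c1cc(OCc4ccccc4)c2c(c1Cl)O[C@H](c5ccc(OCc4ccccc4)c(OCc4ccccc4)c5)[C@H](O)C2 | intermediate

8 | dimer: 8-bromo top unit, (4β→6), 8-chloro lower unit, octa-O-benzyl | O(Cc4ccccc4)c1cc(OCc4ccccc4)c2c(c1Br)O[C@H](c5ccc(OCc4ccccc4)c(OCc4ccccc4)c5)[C@H](O)[C@H]2c1c(OCc4ccccc4)c(Cl)c2c(c1OCc4ccccc4)C[C@@H](O)[C@@H](c5ccc(OCc4ccccc4)c(OCc4ccccc4)c5)O2 | intermediate

9 | C8-lithiated dilithium dialkoxide of 8 (top unit C8–Li, both O3–Li) | O(Cc4ccccc4)c1cc(OCc4ccccc4)c2c(c1[Li])O[C@H](c5ccc(OCc4ccccc4)c(OCc4ccccc4)c5)[C@H](O[Li])[C@H]2c1c(OCc4ccccc4)c(Cl)c2c(c1OCc4ccccc4)C[C@@H](O[Li])[C@@H](c5ccc(OCc4ccccc4)c(OCc4ccccc4)c5)O2 | intermediate (not isolated)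

10 | dimer of units 3 and 4: unhalogenated top unit, (4β→6), 8-chloro lower unit, octa-O-benzyl | O(Cc4ccccc4)c1cc(OCc4ccccc4)c2c(c1)O[C@H](c5ccc(OCc4ccccc4)c(OCc4ccccc4)c5)[C@H](O)[C@H]2c1c(OCc4ccccc4)c(Cl)c2c(c1OCc4ccccc4)C[C@@H](O)[C@@H](c5ccc(OCc4ccccc4)c(OCc4ccccc4)c5)O2 | intermediate

11 | hexadeca-O-benzyl tetramer, Br at C8 of units 1 and 2, Cl at C8 of unit 4, linkages (4β→6), (4β→8), (4β→6) | O(Cc4ccccc4)c1cc(OCc4ccccc4)c2c(c1Br)O[C@H](c5ccc(OCc4ccccc4)c(OCc4ccccc4)c5)[C@H](O)[C@H]2c1c(OCc4ccccc4)c(Br)c2c(c1OCc4ccccc4)[C@H](c1c(OCc4ccccc4)cc(OCc4ccccc4)c3c1O[C@H](c5ccc(OCc4ccccc4)c(OCc4ccccc4)c5)[C@H](O)[C@H]3c1c(OCc4ccccc4)c(Cl)c3c(c1OCc4ccccc4)C[C@@H](O)[C@@H](c5ccc(OCc4ccccc4)c(OCc4ccccc4)c5)O3)[C@@H](O)[C@@H](c5ccc(OCc4ccccc4)c(OCc4ccccc4)c5)O2 | intermediate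

12 | epicatechin-(4β→6)-epicatechin-(4β→8)-epicatechin-(4β→6)-epicatechin | Oc1cc(O)c2c(c1)O[C@H](c1ccc(O)c(O)c1)[C@H](O)[C@H]2c1c(O)cc2c(c1O)[C@H](c1c(O)cc(O)c3c1O[C@H](c1ccc(O)c(O)c1)[C@H](O)[C@H]3c1c(O)cc3c(c1O)C[C@@H](O)[C@@H](c1ccc(O)c(O)c1)O3)[C@@H](O)[C@@H](c1ccc(O)c(O)c1)O2 | target

## Step count and least certain steps

Total steps: 10. Longest linear sequence: 7 steps (1, 2, 3, 4, 5, 9, 10).

**Step 9 (key step).**
- What may go wrong: slow ionisation of 6, because both ring A benzyloxy groups of unit 2 are flanked on both sides and twisted out of conjugation, and slow capture of a dimer-sized cation by a dimer-sized nucleophile. Attack at C6 of unit 3, acid-mediated interflavan scrambling or self-alkylation at C6 of unit 1 could then gain ground.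
- Fallback (2+1+1 order, monomer in place of the dimer nucleophile): setting out from 6 and 3, the same AgOTf activation with 3 in excess should give the trimer F1. The C8–H of 3 is free and its C4 ether is inert to the soft activator. F1 carries units 1 and 2 as in 6, a (4β→8) bond to unit 3, and the 4β-(2-ethoxyethoxy) group of unit 3. TMSOTf-catalysed coupling of F1 with excess 7 then forms the unit 3–unit 4 bond and comes back to the route at 11.

**Step 5.**
- What may go wrong: loss of orthogonality (partial ionisation of the C4–S bond of 5 by silyl triflate or triflic acid, with scrambling), or self-alkylation of 4 at its own C6 competing with the equally deactivated and more hindered C6 of 5.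
- Fallback (use the self-alkylation productively): setting out from 4 alone, Zn(OTf)2 in CH2Cl2 at 0 °C, run to partial conversion, should give the head-to-tail dimer F2. F2 is the 8-bromo unit-(4β→6)-8-bromo unit with the 4β-(2-ethoxyethoxy) group kept on the lower unit. Thiol exchange on F2 as in step 4 (2,6-dimethylbenzenethiol, BF3·OEt2 cat., −78 → −40 °C) returns to the route at 6.

**Step 8.**
- What may go wrong: incomplete exchange, or side reactions of the excess organolithium (deprotonation of benzylic ether positions, butylation of the aryllithium by 1-bromobutane).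
- Fallback (iodine cap on unit 3, magnesium as exchange metal): setting out from 3, iodination at C8 with N-iodosuccinimide gives the 8-iodo electrophile F3. TMSOTf-catalysed coupling of F3 with 7 gives the iodo/chloro dimer F4. Iodine–magnesium exchange on F4 with i-PrMgCl·LiCl (THF, −20 °C; the first two equivalents deprotonate the alcohols) followed by MeOH comes back to the route at 10; the aryl chloride does not exchange.

**Step 6.**
- What may go wrong: poor positional selectivity of the chlorination (C6 against C8) or over-chlorination, since the C8 preference is better established for bromination.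
- Fallback (chlorine by ipso exchange of the C8 bromide): setting out from 2, NBS (CH2Cl2, −78 °C) gives 8-bromo-5,7,3',4'-tetra-O-benzylepicatechin F5. n-BuLi (2.2 equiv, THF, −78 °C) and then C2Cl6 convert F5 into 7, where it rejoins the route.

**Step 10.**
- What may go wrong: incomplete removal of the aryl chloride or of some of the sixteen benzyl ethers, catalyst poisoning by halide, or damage to the free tetramer by the amine (C2 epimerisation, oxidation).
- Fallback (dehalogenation separated from debenzylation): setting out from 11, transfer hydrodehalogenation at the protected stage should give the halogen-free hexadeca-O-benzyl tetramer F6. Conditions: [Pd(allyl)Cl]2 with 1,3-bis(2,6-diisopropylphenyl)imidazolium chloride, NaOt-Bu, i-PrOH/toluene, 60 °C; zerovalent palladium inserts into C–Br and C–Cl and isopropoxide supplies hydride. Amine-free hydrogenolysis of F6 (H2, Pd(OH)2/C, THF/MeOH/H2O) comes back to the route at 12.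

## Further compounds

F1 | step 9 | trimer: units 1 and 2 as in 6 (both 8-bromo), (4β→8) to unit 3 carrying 4β-(2-ethoxyethoxy), dodeca-O-benzyl | O(Cc4ccccc4)c1cc(OCc4ccccc4)c2c(c1Br)O[C@H](c5ccc(OCc4ccccc4)c(OCc4ccccc4)c5)[C@H](O)[C@H]2c1c(OCc4ccccc4)c(Br)c2c(c1OCc4ccccc4)[C@H](c1c(OCc4ccccc4)cc(OCc4ccccc4)c3c1O[C@H](c5ccc(OCc4ccccc4)c(OCc4ccccc4)c5)[C@H](O)[C@H]3OCCOCC)[C@@H](O)[C@@H](c5ccc(OCc4ccccc4)c(OCc4ccccc4)c5)O2
F2 | step 5 | dimer: 8-bromo top unit, (4β→6), 8-bromo lower unit with 4β-(2-ethoxyethoxy) group, octa-O-benzyl | O(Cc4ccccc4)c1cc(OCc4ccccc4)c2c(c1Br)O[C@H](c5ccc(OCc4ccccc4)c(OCc4ccccc4)c5)[C@H](O)[C@H]2c1c(OCc4ccccc4)c(Br)c2c(c1OCc4ccccc4)[C@H](OCCOCC)[C@@H](O)[C@@H](c5ccc(OCc4ccccc4)c(OCc4ccccc4)c5)O2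
F3 | step 8 | 8-iodo-4β-(2-ethoxyethoxy)-5,7,3',4'-tetra-O-benzylepicatechin | O(Cc4ccccc4)c1cc(OCc4ccccc4)c2c(c1I)O[C@H](c5ccc(OCc4ccccc4)c(OCc4ccccc4)c5)[C@H](O)[C@H]2OCCOCC
F4 | step 8 | dimer: 8-iodo top unit, (4β→6), 8-chloro lower unit, octa-O-benzyl | O(Cc4ccccc4)c1cc(OCc4ccccc4)c2c(c1I)O[C@H](c5ccc(OCc4ccccc4)c(OCc4ccccc4)c5)[C@H](O)[C@H]2c1c(OCc4ccccc4)c(Cl)c2c(c1OCc4ccccc4)C[C@@H](O)[C@@H](c5ccc(OCc4ccccc4)c(OCc4ccccc4)c5)O2
F5 | step 6 | 8-bromo-5,7,3',4'-tetra-O-benzylepicatechin | O(Cc4ccccc4)c1cc(OCc4ccccc4)c2c(c1Br)O[C@H](c5ccc(OCc4ccccc4)c(OCc4ccccc4)c5)[C@H](O)C2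
F6 | step 10 | halogen-free hexadeca-O-benzyl tetramer, linkages (4β→6), (4β→8), (4β→6) | O(Cc4ccccc4)c1cc(OCc4ccccc4)c2c(c1)O[C@H](c5ccc(OCc4ccccc4)c(OCc4ccccc4)c5)[C@H](O)[C@H]2c1c(OCc4ccccc4)cc2c(c1OCc4ccccc4)[C@H](c1c(OCc4ccccc4)cc(OCc4ccccc4)c3c1O[C@H](c5ccc(OCc4ccccc4)c(OCc4ccccc4)c5)[C@H](O)[C@H]3c1c(OCc4ccccc4)cc3c(c1OCc4ccccc4)C[C@@H](O)[C@@H](c5ccc(OCc4ccccc4)c(OCc4ccccc4)c5)O3)[C@@H](O)[C@@H](c5ccc(OCc4ccccc4)c(OCc4ccccc4)c5)O2
A1 | alternative 1 | trimer: 8-bromo unit 2, (4β→8), unhalogenated unit 3, (4β→6), 8-chloro unit 4, dodeca-O-benzyl | O(Cc4ccccc4)c1cc(OCc4ccccc4)c2c(c1Br)O[C@H](c5ccc(OCc4ccccc4)c(OCc4ccccc4)c5)[C@H](O)[C@H]2c1c(OCc4ccccc4)cc(OCc4ccccc4)c3c1O[C@H](c5ccc(OCc4ccccc4)c(OCc4ccccc4)c5)[C@H](O)[C@H]3c1c(OCc4ccccc4)c(Cl)c3c(c1OCc4ccccc4)C[C@@H](O)[C@@H](c5ccc(OCc4ccccc4)c(OCc4ccccc4)c5)O3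
A2 | alternative 2 | hexadeca-O-benzyl tetramer from self-coupling of 10, Cl at C8 of units 2 and 4 | O(Cc4ccccc4)c1cc(OCc4ccccc4)c2c(c1)O[C@H](c5ccc(OCc4ccccc4)c(OCc4ccccc4)c5)[C@H](O)[C@H]2c1c(OCc4ccccc4)c(Cl)c2c(c1OCc4ccccc4)[C@H](c1c(OCc4ccccc4)cc(OCc4ccccc4)c3c1O[C@H](c5ccc(OCc4ccccc4)c(OCc4ccccc4)c5)[C@H](O)[C@H]3c1c(OCc4ccccc4)c(Cl)c3c(c1OCc4ccccc4)C[C@@H](O)[C@@H](c5ccc(OCc4ccccc4)c(OCc4ccccc4)c5)O3)[C@@H](O)[C@@H](c5ccc(OCc4ccccc4)c(OCc4ccccc4)c5)O2
A3 | alternative 3 | 2,3-cis 5,7,3',4'-tetra-O-benzyl-3-O-(tert-butyldimethylsilyl)flavan-4-one, C2 and C3 arranged as in 2 | O(Cc4ccccc4)c1cc(OCc4ccccc4)c2c(c1)O[C@H](c5ccc(OCc4ccccc4)c(OCc4ccccc4)c5)[C@H](O[Si](C)(C)C(C)(C)C)C2=O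
A4 | alternative 3 | 6-lithio-8-chloro-5,7,3',4'-tetra-O-benzyl-3-O-(tert-butyldimethylsilyl)epicatechin | O(Cc4ccccc4)c1c([Li])c(OCc4ccccc4)c2c(c1Cl)O[C@H](c5ccc(OCc4ccccc4)c(OCc4ccccc4)c5)[C@H](O[Si](C)(C)C(C)(C)C)C2
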